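**Plan**

Retrosynthetic cuts, in order:
- the formyl oxygen, back to the methyl of an isopropenyl group
- the senecioate O–acyl bond at C1'
- the C1'–H bond, back to a C5 acetyl group
- the side-chain alkene, back to its hydrate, a 2-hydroxypropan-2-yl group on C2
- the C5–acetyl C–C bond, back to C5–Br
- the isovalerate O–acyl bond
- the C3–O bond, the O1–C2 bond and the aryl–prenyl C–C bond

Enabling feature: in the hydrated form, C3 of the dihydrofuran ring (ring B) is a CH2. It is benzylic to the benzene ring (ring A) and gamma to the tertiary side-chain oxygen on C2. A carbamate on that oxygen can therefore take a C3 hydrogen on its own face and return its carbonyl oxygen to the same carbon.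

Forward, rings: 4-bromophenol is prenylated at the ortho carbon. Ring B closes by 5-exo opening of the prenyl epoxide. A temporary six-membered carbonate ring is then closed across C3 and the side-chain oxygen and opened again.

Forward, periphery: the order is C3 isovalerate, C5 acetyl, alkene, C1' carbinol, senecioate, enal. In this order palladium never meets the allylic aryl ether and selenium never meets the methyl ketone.

Stereochemistry: C2 comes from a Shi epoxidation and is inverted once in the ring closure. C3 is relayed from C2 by the tether (cis). C1' comes from a catalyst-controlled transfer hydrogenation.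

Key step: step 6

Remark on numbering: benzofuran numbering is used throughout (O1, C2, C3, C3a, C4–C7, C7a), and C1' is the carbinol carbon on C5. The target is read as (2R,3R,1'S) with the C2 and C3 substituents cis. The C2 descriptor reads S while the side chain carries its tertiary oxygen. It reads R in the C3 bromide and once the side chain is an alkene. Only the CIP ranking changes, never the geometry.

Assumption: AcOBr cannot be bought and is made from AgOAc and Br2 directly before use. Every numbered starting material is commercial.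

**Step 1**
Reactants: 1 4-bromophenol; 2 prenyl bromide (1-bromo-3-methylbut-2-ene)
Product: 3 4-bromo-2-(3-methylbut-2-en-1-yl)phenol
Conditions: NaH, toluene, 0 °C; then 2, 0 °C to rt
Reagents that add atoms: none
Why: Ortho-selective C-alkylation of a phenoxide: in toluene the sodium phenoxide reacts as a tight ion pair that steers the allylic bromide to the ortho carbon instead of oxygen, and the para carbon is already occupied by bromine.

**Step 2**
Reactants: 3 4-bromo-2-(3-methylbut-2-en-1-yl)phenol
Product: 4 [4-bromo-2-(3-methylbut-2-en-1-yl)phenoxy](tert-butyl)dimethylsilane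
Conditions: TBSCl, imidazole, DMF, rt
Reagents that add atoms: tert-butyldimethylsilyl chloride, CC(C)(C)[Si](C)(C)Cl
Why: Standard imidazole-promoted O-silylation, chosen because the free phenol would be oxidised in step 3 and an aryl acetate would be hydrolysed at the pH of that step.

**Step 3**
Reactants: 4 [4-bromo-2-(3-methylbut-2-en-1-yl)phenoxy](tert-butyl)dimethylsilane
Product: 5 (4-bromo-2-{[(2R)-3,3-dimethyloxiran-2-yl]methyl}phenoxy)(tert-butyl)dimethylsilane
Conditions: D-fructose-derived Shi ketone (1,2:4,5-di-O-isopropylidene-β-D-erythro-2,3-hexodiulo-2,6-pyranose, 30 mol %), KHSO5 (as 2KHSO5·KHSO4·K2SO4), K2CO3, Bu4NHSO4 (cat.), MeCN–CH2(OMe)2 / aq Na2B4O7–Na2EDTA buffer (pH 10.5), 0 °C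
Reagents that add atoms: potassium peroxymonosulfate, [K+].[O-]S(=O)(=O)OO
Why: Shi asymmetric epoxidation: the chiral dioxirane formed from the ketone and KHSO5 transfers oxygen to the trisubstituted alkene through the spiro transition state, which in the D-fructose series gives the (R)-epoxide of a prenyl group.

**Step 4**
Reactants: 5 (4-bromo-2-{[(2R)-3,3-dimethyloxiran-2-yl]methyl}phenoxy)(tert-butyl)dimethylsilane
Product: 7 2-[(2S)-5-bromo-2,3-dihydro-1-benzofuran-2-yl]propan-2-ol, via epoxy phenol 6 (not isolated)
Conditions: Bu4NF, THF, 0 °C to rt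
Reagents that add atoms: none
Why: Fluoride desilylation followed by base-mode intramolecular epoxide opening: the phenoxide attacks the secondary epoxide carbon in a 5-exo-tet SN2 process with inversion, so the (R)-epoxide becomes (S)-configured C2 and the tertiary carbinol is released, whereas the 6-endo chromanol pathway would need acid.

**Step 5**
Reactants: 7 2-[(2S)-5-bromo-2,3-dihydro-1-benzofuran-2-yl]propan-2-ol; 8 2,2,2-trifluoroethyl isocyanate
Product: 9 2-[(2S)-5-bromo-2,3-dihydro-1-benzofuran-2-yl]propan-2-yl N-(2,2,2-trifluoroethyl)carbamate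
Conditions: 8, CuCl (20 mol %), DMF, rt
Reagents that add atoms: none
Why: Urethane formation by CuCl-catalysed addition of a hindered tertiary alcohol to an electron-poor isocyanate, which touches no stereocentre.

**Step 6**
Reactants: 9 2-[(2S)-5-bromo-2,3-dihydro-1-benzofuran-2-yl]propan-2-yl N-(2,2,2-trifluoroethyl)carbamate
Product: 13 cis-fused six-membered cyclic carbonate of (2S,3R)-5-bromo-2-(2-hydroxypropan-2-yl)-2,3-dihydro-1-benzofuran-3-ol, via N-bromocarbamate 10 (not isolated), via C3 bromide 11 (not isolated), via cyclic iminocarbonate 12 (not isolated)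
Conditions: AcOBr (1.0 equiv, from AgOAc + Br2), CH2Cl2, 0 °C, dark; CBr4, PhCF3, hν (visible flood lamp), 10–20 °C; Ag2CO3 added to the photolysate, rt, dark; AcOH–H2O, rt
Reagents that add atoms: water, O (oxygen of the new C=O); acetyl hypobromite, CC(=O)OBr (its bromine is present only in 10 and 11)
Why: The carbamate N–H is exchanged for N–Br by AcOBr, visible light breaks that weak bond, and the electrophilic carbamoyl nitrogen radical reaches across a seven-membered array (1,6-hydrogen shift) to pull off the C3 hydrogen on the side-chain face, after which the benzylic radical is brominated by 10 or CBr4 and the chain goes on. Ag2CO3 (monovalent silver) then abstracts bromide while the carbamate carbonyl oxygen bonds to C3 in a 6-exo-tet closure to iminocarbonate 12, and aqueous AcOH swaps the =NCH2CF3 unit for =O because weakly basic trifluoroethylamine is the best leaving group of the tetrahedral intermediate. The closest known chemistry is the Hofmann–Löffler–Freytag-type synthesis of 1,3-diols from N-trifluoroethyl carbamates, established for benzylic and tertiary C–H bonds. The C3 stereocentre is dictated by C2, since an O–C–O tether anchored on the C2 side chain can span to C3 only on its own face of the almost flat five-membered ring, so backside displacement of the trans bromide (expected to prevail because bromine arrives anti to the bulky substituent) and capture of a free cation both converge on the cis-fused (2S,3R) product. The step needs C3–H to be chosen over C2–H, the geminal methyl groups and the arene C7–H: C3–H is the only gamma and the only benzylic hydrogen, the beta hydrogens would call for a six-membered transition state that the planar carbamoyl radical does not adopt, and the C5 bromine blocks the para position and lowers the ring nucleophilicity so that one equivalent of AcOBr at 0 °C in the dark should be consumed at nitrogen. Loss of HBr to the aromatic benzofuran is countered by keeping 11 cool, never concentrating it, and by the syn relation of C2–H and bromine in the trans bromide, which rules out an anti elimination.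

**Step 7**
Reactants: 13 cis-fused cyclic carbonate
Product: 14 (2S,3R)-5-bromo-2-(2-hydroxypropan-2-yl)-2,3-dihydro-1-benzofuran-3-ol
Conditions: K2CO3 (20 mol %), MeOH, 0 °C to rt
Reagents that add atoms: none
Why: Base-catalysed transesterification (methanolysis) breaks only the acyl–oxygen bonds of the carbonate, so C2 and C3 keep their configuration.

**Step 8**
Reactants: 14 (2S,3R)-5-bromo-2-(2-hydroxypropan-2-yl)-2,3-dihydro-1-benzofuran-3-ol; 15 isovaleryl chloride (3-methylbutanoyl chloride)
Product: 16 (2S,3R)-5-bromo-2-(2-hydroxypropan-2-yl)-2,3-dihydro-1-benzofuran-3-yl 3-methylbutanoate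
Conditions: 15 (1.1 equiv), pyridine, 4-(dimethylamino)pyridine (5 mol %), CH2Cl2, 0 °C
Reagents that add atoms: none
Why: Nucleophile-catalysed acylation with steric discrimination: the secondary benzylic C3 hydroxyl is esterified while the tertiary hydroxyl does not react with about one equivalent of the acid chloride at 0 °C.

**Step 9**
Reactants: 16 (2S,3R)-5-bromo-2-(2-hydroxypropan-2-yl)-2,3-dihydro-1-benzofuran-3-yl 3-methylbutanoate; 17 tributyl(1-ethoxyvinyl)stannane
Product: 19 (2S,3R)-5-acetyl-2-(2-hydroxypropan-2-yl)-2,3-dihydro-1-benzofuran-3-yl 3-methylbutanoate, via aryl enol ether 18 (not isolated)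
Conditions: 17, PdCl2(PPh3)2 (5 mol %), toluene, 100 °C; then 1 M aq HCl, THF, 0 °C
Reagents that add atoms: water, O
Why: Stille coupling with an acetyl anion equivalent followed by mild hydrolysis of the aryl enol ether, carried out while the C2 side chain is still saturated so that zerovalent palladium finds no allylic aryl ether to ionise.

**Step 10**
Reactants: 19 (2S,3R)-5-acetyl-2-(2-hydroxypropan-2-yl)-2,3-dihydro-1-benzofuran-3-yl 3-methylbutanoate
Product: 20 (2R,3R)-5-acetyl-2-(prop-1-en-2-yl)-2,3-dihydro-1-benzofuran-3-yl 3-methylbutanoate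
Conditions: methyl N-(triethylammoniosulfonyl)carbamate (Burgess reagent), toluene, 60 °C
Reagents that add atoms: none
Why: Burgess dehydration: the tertiary sulfamate ester collapses by syn elimination towards one of the six methyl hydrogens rather than the single, inductively deactivated C2–H, a regiochemistry known for 2-(2-hydroxypropan-2-yl)dihydrobenzofurans, and the acetyl group para to O1 keeps the C3 ester from ionising.

**Step 11**
Reactants: 20 (2R,3R)-5-acetyl-2-(prop-1-en-2-yl)-2,3-dihydro-1-benzofuran-3-yl 3-methylbutanoate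
Product: 21 (2R,3R)-5-[(1S)-1-hydroxyethyl]-2-(prop-1-en-2-yl)-2,3-dihydro-1-benzofuran-3-yl 3-methylbutanoate
Conditions: RuCl[(S,S)-TsDPEN](p-cymene) (1 mol %; TsDPEN = N-tosyl-1,2-diphenylethane-1,2-diamine), HCO2H–Et3N (5:2), 30 °C
Reagents that add atoms: none
Why: Noyori–Ikariya asymmetric transfer hydrogenation: the (S,S) catalyst hands hydride to the Re face of aryl methyl ketones by an outer-sphere mechanism, which sets (S) at C1' under catalyst control and leaves the alkene and the ester alone.

**Step 12**
Reactants: 21 (2R,3R)-5-[(1S)-1-hydroxyethyl]-2-(prop-1-en-2-yl)-2,3-dihydro-1-benzofuran-3-yl 3-methylbutanoate; 22 senecioic acid (3-methylbut-2-enoic acid)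
Product: 23 (1S)-1-[(2R,3R)-3-(3-methylbutanoyloxy)-2-(prop-1-en-2-yl)-2,3-dihydro-1-benzofuran-5-yl]ethyl 3-methylbut-2-enoate
Conditions: 22, N,N'-dicyclohexylcarbodiimide (DCC), 4-(dimethylamino)pyridine (10 mol %), CH2Cl2, 0 °C to rt
Reagents that add atoms: none
Why: Steglich esterification forms the ester at the O–H bond, so C1' stays (S), and carbodiimide activation avoids the vinylketene route by which the acid chloride with amine bases shifts the double bond out of conjugation.

**Step 13**
Reactants: 23 (1S)-1-[(2R,3R)-3-(3-methylbutanoyloxy)-2-(prop-1-en-2-yl)-2,3-dihydro-1-benzofuran-5-yl]ethyl 3-methylbut-2-enoate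
Product: 25 (1S)-1-[(2R,3R)-3-(3-methylbutanoyloxy)-2-(3-oxoprop-1-en-2-yl)-2,3-dihydro-1-benzofuran-5-yl]ethyl 3-methylbut-2-enoate (target), via allylic alcohol 24 (not isolated)
Conditions: SeO2 (30 mol %), t-BuOOH (decane solution), CH2Cl2, rt; filtration, then MnO2, CH2Cl2, rt
Reagents that add atoms: tert-butyl hydroperoxide, CC(C)(C)OO (its oxygen is passed on through SeO2)
Why: Riley allylic oxidation (ene reaction, then [2,3]-sigmatropic shift) takes place at the methyl group of the isolated 1,1-disubstituted alkene because the senecioate alkene is deactivated by ester conjugation, MnO2 carries the allylic alcohol on to the enal under neutral conditions, and no stereocentre is involved.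

**Compound list**

1 | 4-bromophenol | Oc1ccc(Br)cc1 | starting material
2 | prenyl bromide | CC(C)=CCBr | starting material
3 | 4-bromo-2-(3-methylbut-2-en-1-yl)phenol | CC(C)=CCc1cc(Br)ccc1O | intermediate
4 | [4-bromo-2-(3-methylbut-2-en-1-yl)phenoxy](tert-butyl)dimethylsilane | CC(C)=CCc1cc(Br)ccc1O[Si](C)(C)C(C)(C)C | intermediate
5 | (4-bromo-2-{[(2R)-3,3-dimethyloxiran-2-yl]methyl}phenoxy)(tert-butyl)dimethylsilane | CC1(C)O[C@@H]1Cc1cc(Br)ccc1O[Si](C)(C)C(C)(C)C | intermediate
6 | 4-bromo-2-{[(2R)-3,3-dimethyloxiran-2-yl]methyl}phenol (reacts as its phenoxide, not isolated) | CC1(C)O[C@@H]1Cc1cc(Br)ccc1O | intermediate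
7 | 2-[(2S)-5-bromo-2,3-dihydro-1-benzofuran-2-yl]propan-2-ol | CC(C)(O)[C@H]1Oc2ccc(Br)cc2C1 | intermediate
8 | 2,2,2-trifluoroethyl isocyanate | O=C=NCC(F)(F)F | starting material
9 | 2-[(2S)-5-bromo-2,3-dihydro-1-benzofuran-2-yl]propan-2-yl N-(2,2,2-trifluoroethyl)carbamate | FC(F)(F)CNC(=O)OC(C)(C)[C@H]1Oc2ccc(Br)cc2C1 | intermediate
10 | 2-[(2S)-5-bromo-2,3-dihydro-1-benzofuran-2-yl]propan-2-yl N-bromo-N-(2,2,2-trifluoroethyl)carbamate (not isolated) | FC(F)(F)CN(Br)C(=O)OC(C)(C)[C@H]1Oc2ccc(Br)cc2C1 | intermediate
11 | 2-[(2R,3S)-3,5-dibromo-2,3-dihydro-1-benzofuran-2-yl]propan-2-yl N-(2,2,2-trifluoroethyl)carbamate (trans epimer drawn, expected to prevail; not isolated) | FC(F)(F)CNC(=O)OC(C)(C)[C@H]1Oc2ccc(Br)cc2[C@@H]1Br | intermediate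
12 | cis-fused cyclic N-(2,2,2-trifluoroethyl)iminocarbonate of diol 14, (2S,3R) (not isolated) | CC1(C)[C@H]2Oc3ccc(Br)cc3[C@H]2OC(=NCC(F)(F)F)O1 | intermediate
13 | cis-fused six-membered cyclic carbonate of diol 14, (2S,3R) | CC1(C)[C@H]2Oc3ccc(Br)cc3[C@H]2OC(=O)O1 | intermediate
14 | (2S,3R)-5-bromo-2-(2-hydroxypropan-2-yl)-2,3-dihydro-1-benzofuran-3-ol | CC(C)(O)[C@H]1Oc2ccc(Br)cc2[C@H]1O | intermediate
15 | isovaleryl chloride | CC(C)CC(=O)Cl | starting material
16 | (2S,3R)-5-bromo-2-(2-hydroxypropan-2-yl)-2,3-dihydro-1-benzofuran-3-yl 3-methylbutanoate | CC(C)(O)[C@H]1Oc2ccc(Br)cc2[C@H]1OC(=O)CC(C)C | intermediate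
17 | tributyl(1-ethoxyvinyl)stannane | CCCC[Sn](CCCC)(CCCC)C(=C)OCC | starting material
18 | (2S,3R)-5-(1-ethoxyethenyl)-2-(2-hydroxypropan-2-yl)-2,3-dihydro-1-benzofuran-3-yl 3-methylbutanoate (not isolated) | CC(C)(O)[C@H]1Oc2ccc(C(=C)OCC)cc2[C@H]1OC(=O)CC(C)C | intermediate
19 | (2S,3R)-5-acetyl-2-(2-hydroxypropan-2-yl)-2,3-dihydro-1-benzofuran-3-yl 3-methylbutanoate | CC(C)(O)[C@H]1Oc2ccc(C(C)=O)cc2[C@H]1OC(=O)CC(C)C | intermediate
20 | (2R,3R)-5-acetyl-2-(prop-1-en-2-yl)-2,3-dihydro-1-benzofuran-3-yl 3-methylbutanoate | C=C(C)[C@H]1Oc2ccc(C(C)=O)cc2[C@H]1OC(=O)CC(C)C | intermediate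
21 | (2R,3R)-5-[(1S)-1-hydroxyethyl]-2-(prop-1-en-2-yl)-2,3-dihydro-1-benzofuran-3-yl 3-methylbutanoate | C=C(C)[C@H]1Oc2ccc([C@H](C)O)cc2[C@H]1OC(=O)CC(C)C | intermediate
22 | senecioic acid (3-methylbut-2-enoic acid) | CC(C)=CC(=O)O | starting material
23 | (1S)-1-[(2R,3R)-3-(3-methylbutanoyloxy)-2-(prop-1-en-2-yl)-2,3-dihydro-1-benzofuran-5-yl]ethyl 3-methylbut-2-enoate | C=C(C)[C@H]1Oc2ccc([C@H](C)OC(=O)C=C(C)C)cc2[C@H]1OC(=O)CC(C)C | intermediate
24 | (1S)-1-[(2R,3R)-2-(3-hydroxyprop-1-en-2-yl)-3-(3-methylbutanoyloxy)-2,3-dihydro-1-benzofuran-5-yl]ethyl 3-methylbut-2-enoate (not isolated) | C=C(CO)[C@H]1Oc2ccc([C@H](C)OC(=O)C=C(C)C)cc2[C@H]1OC(=O)CC(C)C | intermediate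
25 | (1S)-1-[(2R,3R)-3-(3-methylbutanoyloxy)-2-(3-oxoprop-1-en-2-yl)-2,3-dihydro-1-benzofuran-5-yl]ethyl 3-methylbut-2-enoate | C=C(C=O)[C@H]1Oc2ccc([C@H](C)OC(=O)C=C(C)C)cc2[C@H]1OC(=O)CC(C)C | target

**Step count**

Total steps: 13. Longest linear sequence: 13 steps, from 1. Compounds 2, 8, 15, 17 and 22 enter as bought.

**Steps most likely to fail**

**Step 6.** Three things may go wrong:
- Electrophilic bromination of the arene at C7 may outrun N-bromination.
- The hydrogen shift may be inefficient on this rigid bicycle.
- The C3 bromide may shed HBr and aromatise before the ring closes.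

The fallback sets out from 7 and comes back at 13. It gives up the directed nitrogen-radical step for an intermolecular bromine-atom chain, and its nitrogen-free tether needs no electrophilic N-brominating agent. Alcohol 7 would be deprotonated with KN(SiMe3)2 and acylated with Boc2O to the mixed tert-butyl carbonate F1. Wohl–Ziegler bromination (NBS, visible light, PhCF3, rt) should attack the only benzylic carbon and give the trans C3 bromide F2. Ag2CO3 in CH2Cl2 would then drive neighbouring-group attack of the carbonate carbonyl oxygen on C3, with the tert-butyl group leaving as 2-methylpropene. This gives 13 directly, again cis because of the tether length.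

**Step 13.** Three things may go wrong:
- The selenium ene reaction may also engage the methyl groups of the senecioate.
- It may be slow because the alkene is inductively deactivated by O1.
- The acid-sensitive C1' ester may ionise during a long reaction.

The fallback sets out from 21 and comes back at 25. It oxidises the side chain before the senecioate exists. Carbinol 21 would be silylated (TBSCl, imidazole) to the C1' silyl ether F3. SeO2/t-BuOOH would oxidise this to the allylic alcohol F4, and MnO2 would take it on to the silylated enal F5. HF·pyridine would desilylate it to the hydroxy enal F6. Esterification with 22 under the conditions of step 12 would come last and give 25.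

**Step 10.** Proton loss may occur from C2 instead of a methyl group, or the cis C3 ester carbonyl may participate at the developing tertiary cation. Either path opens the way to acyl scrambling and to loss of isovaleric acid with aromatisation.

The fallback sets out from 14 and comes back at 20. While the alkene is made, the C3 oxygen carries a silyl ether, which can neither participate nor leave, and the isovalerate is attached afterwards. Diol 14 would be silylated at the secondary hydroxyl (TBSCl, imidazole, DMF) to the C3 silyl ether F7. Coupling with 17 as in step 9 would pass through the silylated enol ether F8 to the silylated ketone F9. The Burgess reagent would dehydrate this to the isopropenyl silyl ether F10. Bu4NF buffered with AcOH would desilylate it to the free C3 alcohol F11. Acylation with 15 as in step 8 would give 20.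

**Further compounds**

F1 | step 6 | tert-butyl 2-[(2S)-5-bromo-2,3-dihydro-1-benzofuran-2-yl]propan-2-yl carbonate | CC(C)(C)OC(=O)OC(C)(C)[C@H]1Oc2ccc(Br)cc2C1
F2 | step 6 | tert-butyl 2-[(2R,3S)-3,5-dibromo-2,3-dihydro-1-benzofuran-2-yl]propan-2-yl carbonate | CC(C)(C)OC(=O)OC(C)(C)[C@H]1Oc2ccc(Br)cc2[C@@H]1Br
F3 | step 13 | (2R,3R)-5-[(1S)-1-(tert-butyldimethylsilyloxy)ethyl]-2-(prop-1-en-2-yl)-2,3-dihydro-1-benzofuran-3-yl 3-methylbutanoate | C=C(C)[C@H]1Oc2ccc([C@H](C)O[Si](C)(C)C(C)(C)C)cc2[C@H]1OC(=O)CC(C)C
F4 | step 13 | (2R,3R)-5-[(1S)-1-(tert-butyldimethylsilyloxy)ethyl]-2-(3-hydroxyprop-1-en-2-yl)-2,3-dihydro-1-benzofuran-3-yl 3-methylbutanoate | C=C(CO)[C@H]1Oc2ccc([C@H](C)O[Si](C)(C)C(C)(C)C)cc2[C@H]1OC(=O)CC(C)C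
F5 | step 13 | (2R,3R)-5-[(1S)-1-(tert-butyldimethylsilyloxy)ethyl]-2-(3-oxoprop-1-en-2-yl)-2,3-dihydro-1-benzofuran-3-yl 3-methylbutanoate | C=C(C=O)[C@H]1Oc2ccc([C@H](C)O[Si](C)(C)C(C)(C)C)cc2[C@H]1OC(=O)CC(C)C
F6 | step 13 | (2R,3R)-5-[(1S)-1-hydroxyethyl]-2-(3-oxoprop-1-en-2-yl)-2,3-dihydro-1-benzofuran-3-yl 3-methylbutanoate | C=C(C=O)[C@H]1Oc2ccc([C@H](C)O)cc2[C@H]1OC(=O)CC(C)C
F7 | step 10 | 2-[(2S,3R)-5-bromo-3-(tert-butyldimethylsilyloxy)-2,3-dihydro-1-benzofuran-2-yl]propan-2-ol | CC(C)(O)[C@H]1Oc2ccc(Br)cc2[C@H]1O[Si](C)(C)C(C)(C)C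
F8 | step 10 | 2-[(2S,3R)-3-(tert-butyldimethylsilyloxy)-5-(1-ethoxyethenyl)-2,3-dihydro-1-benzofuran-2-yl]propan-2-ol | CC(C)(O)[C@H]1Oc2ccc(C(=C)OCC)cc2[C@H]1O[Si](C)(C)C(C)(C)C
F9 | step 10 | 1-[(2S,3R)-3-(tert-butyldimethylsilyloxy)-2-(2-hydroxypropan-2-yl)-2,3-dihydro-1-benzofuran-5-yl]ethanone | CC(C)(O)[C@H]1Oc2ccc(C(C)=O)cc2[C@H]1O[Si](C)(C)C(C)(C)C
F10 | step 10 | 1-[(2R,3R)-3-(tert-butyldimethylsilyloxy)-2-(prop-1-en-2-yl)-2,3-dihydro-1-benzofuran-5-yl]ethanone | C=C(C)[C@H]1Oc2ccc(C(C)=O)cc2[C@H]1O[Si](C)(C)C(C)(C)C
F11 | step 10 | 1-[(2R,3R)-3-hydroxy-2-(prop-1-en-2-yl)-2,3-dihydro-1-benzofuran-5-yl]ethanone | C=C(C)[C@H]1Oc2ccc(C(C)=O)cc2[C@H]1O
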